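**Plan** (flavanone locants C2–C8a and O1; piperidine atoms marked "pip")

- Cuts, in retrosynthetic order:
  - C2–C1' (ring B taken off a chromone);
  - O1–C2, C2–C3 and C4–C4a (ring C back to an aryllithium, an acetyl donor and a one-carbon amide acetal);
  - N–C2(pip);
  - C2(pip)–C3(pip), as the double bond of an E-styrene.
- Enabling feature: C2(pip) sits on C6 of ring A, between the oxygens on C5 and C7 and opposite O1 on C8a. It is therefore the exocyclic carbon of a strongly stabilised ortho-quinone methide of ring A, reachable by protonating a 2-alkenylresorcinol.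
- Forward order: the side chain is joined to ring A by olefination, the piperidine is closed on the quinone methide, and the carbamate is reduced to N-methyl. Ring C is then built on the only unmasked oxygen (para to the piperidine, which gives the 6- and excludes the 8-substituted isomer), and ring B is added last.
- Stereochemistry: C2(pip) (S) comes from a chiral phosphoric acid and C2 (S) from a rhodium/chiral diene conjugate arylation. Both are catalyst-controlled.
- Protecting groups guard the stereocentres: the two flanking phenols are benzylated straight after the cyclisation so the C–N bond cannot reopen, and the last step is a neutral hydrogenolysis.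

Key step: step 8

Assumption: the hand of the phosphoric acid (step 8) and of the diene ligand (step 14) is chosen by analogy with simpler substrates; both antipodes of each are commercial, so the opposite one is taken if the first run shows the reverse sense.

Step 1
Reactants: 1 4-aminobutan-1-ol; 2 methyl chloroformate
Product: 3 methyl (4-hydroxybutyl)carbamate
Conditions: NaHCO3, THF/H2O, 0 °C → rt
Reagents that add atoms: none
Why: Schotten–Baumann N-acylation, in which the amine is far more nucleophilic than the primary alcohol, so only the carbamate forms, and its carbonyl carbon is the later N-methyl carbon.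

Step 2
Reactants: 3 methyl (4-hydroxybutyl)carbamate
Product: 4 methyl {4-[(1-phenyl-1H-tetrazol-5-yl)sulfanyl]butyl}carbamate
Conditions: 1-phenyl-1H-tetrazole-5-thiol, PPh3, DIAD, THF, 0 °C → rt
Reagents that add atoms: 1-phenyl-1H-tetrazole-5-thiol, Sc1nnnn1-c1ccccc1
Why: Mitsunobu thioetherification, in which the acidic tetrazolethiol is alkylated by the activated primary alcohol while the carbamate N–H is too weakly acidic to compete.

Step 3
Reactants: 4 methyl {4-[(1-phenyl-1H-tetrazol-5-yl)sulfanyl]butyl}carbamate
Product: 5 methyl {4-[(1-phenyl-1H-tetrazol-5-yl)sulfonyl]butyl}carbamate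
Conditions: 30% aq. H2O2, (NH4)6Mo7O24·4H2O (cat.), EtOH, 0 °C → rt
Reagents that add atoms: hydrogen peroxide, OO
Why: Molybdate-catalysed peroxide oxidation of a sulfide to the sulfone is the standard entry to Julia–Kocienski reagents and leaves the carbamate untouched.

Step 4
Reactants: 6 2,4,6-trihydroxybenzaldehyde
Product: 7 2,6-dihydroxy-4-(methoxymethoxy)benzaldehyde
Conditions: MOMCl (0.95 equiv), K2CO3 (1.0 equiv), acetone, 0 °C → rt
Reagents that add atoms: chloromethyl methyl ether, COCCl
Why: Regioselective Williamson-type O-alkylation, in which the C4 hydroxyl (para to the formyl group and not hydrogen-bonded to it) is the most acidic and is ionised first by one equivalent of weak base, so a slight deficit of the chloride should favour the 4-O-MOM ether, with over-alkylated material removed by chromatography.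

Step 5
Reactants: 7 2,6-dihydroxy-4-(methoxymethoxy)benzaldehyde
Product: 8 4-(methoxymethoxy)-2,6-bis(prop-2-en-1-yloxy)benzaldehyde
Conditions: allyl bromide (3 equiv), K2CO3, DMF, 50 °C
Reagents that add atoms: allyl bromide, C=CCBr
Why: Williamson etherification under more forcing conditions caps both chelated ortho hydroxyls with a group that, unlike a silyl group, cannot migrate to the alkoxide formed in the next step and that comes off later without acid.

Step 6
Reactants: 5 methyl {4-[(1-phenyl-1H-tetrazol-5-yl)sulfonyl]butyl}carbamate; 8 4-(methoxymethoxy)-2,6-bis(prop-2-en-1-yloxy)benzaldehyde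
Product: 10 methyl {(4E)-5-[4-(methoxymethoxy)-2,6-bis(prop-2-en-1-yloxy)phenyl]pent-4-en-1-yl}carbamate, via dipotassiated sulfone 9 (not isolated)
Conditions: 5, KN(SiMe3)2 (2.1 equiv per 5), DME, −60 °C; then 8, −60 °C → rt; H2O
Reagents that add atoms: none
Why: Julia–Kocienski olefination, in which the second equivalent of base covers the carbamate N–H, the adduct with the non-enolisable electron-rich aldehyde undergoes Smiles rearrangement and loses SO2, and phenyltetrazolyl sulfones with aromatic aldehydes favour the E alkene, the isomer that can lie coplanar with ring A and so be protonated easily in step 8.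

Step 7
Reactants: 10 methyl {(4E)-5-[4-(methoxymethoxy)-2,6-bis(prop-2-en-1-yloxy)phenyl]pent-4-en-1-yl}carbamate
Product: 11 methyl {(4E)-5-[2,6-dihydroxy-4-(methoxymethoxy)phenyl]pent-4-en-1-yl}carbamate
Conditions: Pd(PPh3)4 (5 mol %), morpholine (10 equiv), degassed THF, rt; chromatography on Et3N-deactivated silica
Reagents that add atoms: none
Why: Tsuji–Trost-type deallylation, in which zerovalent palladium ionises the aryl allyl ethers and morpholine traps the allyl fragments under mildly basic conditions, so the acid-sensitive alkenylresorcinol is released without premature racemic cyclisation.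

Step 8
Reactants: 11 methyl {(4E)-5-[2,6-dihydroxy-4-(methoxymethoxy)phenyl]pent-4-en-1-yl}carbamate
Product: 13 methyl (2S)-2-[2,6-dihydroxy-4-(methoxymethoxy)phenyl]piperidine-1-carboxylate, via ortho-quinone methide 12 (not isolated)
Conditions: (R)-3,3'-bis(2,4,6-triisopropylphenyl)-1,1'-binaphthyl-2,2'-diyl hydrogen phosphate (10 mol %), 4 Å MS, toluene/CH2Cl2 (0.02 M), −30 °C; Et3N quench
Reagents that add atoms: none
Why: Proposed new method: the acid gives its proton to the alkene carbon remote from ring A (the later C3 of the piperidine) while its phosphoryl oxygen holds an ortho O–H, which turns 11 into the hydrogen-bonded ortho-quinone methide 12, and the carbamate N–H, bound to the same phosphate, then adds through nitrogen to the exocyclic carbon so that ring A rearomatises. The closest known reactions are chiral phosphoric acid-catalysed conjugate additions of nitrogen and oxygen nucleophiles to ortho-quinone methides made from ortho-hydroxybenzyl alcohols, the acid-triggered conversion of ortho-hydroxystyrenes into such quinone methides followed by enantioselective trapping, and chiral Brønsted acid-catalysed intramolecular hydroamination of dienes; what is new is a tethered carbamate closing a piperidine in this way. The ring closes in the 6-exo-trig mode, because the attacked C=C bond lies outside the new ring. The only new stereocentre, C2 of the piperidine, is set by the chiral phosphate, which bridges the quinone methide oxygen and the N–H and so leaves one face of the planar exocyclic carbon open. The step needs N- over O-attack (oxygen would have to close an eight-membered ring), cyclisation over dimerisation (high dilution) and the catalysed over the uncatalysed path (low temperature, non-polar medium, acid-free glassware); the three oxygen donors on ring A (two ortho, one para) are what let so weak an acid protonate the alkene, and the carbamate is not basic enough to neutralise the catalyst. Because the product could ionise again, the reaction is stopped at full conversion and 13 is benzylated directly.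

Step 9
Reactants: 13 methyl (2S)-2-[2,6-dihydroxy-4-(methoxymethoxy)phenyl]piperidine-1-carboxylate
Product: 14 methyl (2S)-2-[2,6-bis(benzyloxy)-4-(methoxymethoxy)phenyl]piperidine-1-carboxylate
Conditions: BnBr (2.5 equiv), K2CO3, DMF, rt
Reagents that add atoms: benzyl bromide, BrCc1ccccc1
Why: Williamson benzylation of both phenols is done at once because capping the ortho oxygens removes the quinone methide pathway by which the new C–N bond could reopen and the stereocentre racemise.

Step 10
Reactants: 14 methyl (2S)-2-[2,6-bis(benzyloxy)-4-(methoxymethoxy)phenyl]piperidine-1-carboxylate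
Product: 15 (2S)-2-[2,6-bis(benzyloxy)-4-(methoxymethoxy)phenyl]-1-methylpiperidine
Conditions: LiAlH4, THF, 0 °C → reflux; aq. NaOH work-up
Reagents that add atoms: none
Why: Hydride reduction of a carbamate to the N-methylamine (through formamide and iminium stages) touches neither the benzyl and MOM ethers nor the stereocentre.

Step 11
Reactants: 15 (2S)-2-[2,6-bis(benzyloxy)-4-(methoxymethoxy)phenyl]-1-methylpiperidine; 16 N-methoxy-N-methylacetamide
Product: 18 1-{2,4-bis(benzyloxy)-6-(methoxymethoxy)-3-[(2S)-1-methylpiperidin-2-yl]phenyl}ethan-1-one, via aryllithium 17 (not isolated)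
Conditions: n-BuLi (1.2 equiv), THF, −20 → 0 °C; then 16, −78 → 0 °C; H2O
Reagents that add atoms: none
Why: Directed ortho-metalation, in which the MOM ether and the neighbouring benzyloxy group together direct lithiation to one of the two equivalent free positions of ring A, and the N-methoxy-N-methylamide stops at the ketone through its chelated tetrahedral adduct.

Step 12
Reactants: 18 1-{2,4-bis(benzyloxy)-6-(methoxymethoxy)-3-[(2S)-1-methylpiperidin-2-yl]phenyl}ethan-1-one; 19 N,N-dimethylformamide dimethyl acetal
Product: 20 (2E)-1-{2,4-bis(benzyloxy)-6-(methoxymethoxy)-3-[(2S)-1-methylpiperidin-2-yl]phenyl}-3-(dimethylamino)prop-2-en-1-one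
Conditions: 19 (5 equiv), toluene, 110 °C
Reagents that add atoms: none
Why: Condensation of the methyl ketone with the amide acetal (enaminone synthesis) adds the one carbon that becomes C2 of ring C, and with every phenol masked the benzylic amine cannot eliminate on heating.

Step 13
Reactants: 20 (2E)-1-{2,4-bis(benzyloxy)-6-(methoxymethoxy)-3-[(2S)-1-methylpiperidin-2-yl]phenyl}-3-(dimethylamino)prop-2-en-1-one
Product: 22 5,7-bis(benzyloxy)-6-[(2S)-1-methylpiperidin-2-yl]-4H-chromen-4-one, via free-phenol enaminone 21 (not isolated)
Conditions: HCl (2 M in MeOH), 40 °C; then aq. NaHCO3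
Reagents that add atoms: none
Why: Acidic acetal cleavage frees only the oxygen para to the piperidine, which adds to the enaminone and expels dimethylamine (addition–elimination chromone synthesis), so ring C can form only with the 6-substituted pattern, and the protonated amine on the now acylated ring should not ionise under these mild conditions.

Step 14
Reactants: 22 5,7-bis(benzyloxy)-6-[(2S)-1-methylpiperidin-2-yl]-4H-chromen-4-one; 23 [4-(benzyloxy)phenyl]boronic acid
Product: 24 (2S)-5,7-bis(benzyloxy)-2-[4-(benzyloxy)phenyl]-6-[(2S)-1-methylpiperidin-2-yl]-2,3-dihydro-4H-chromen-4-one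
Conditions: 23 (2.5 equiv), [RhCl(C2H4)2]2 (2.5 mol %), (1S,4S)-2,5-diphenylbicyclo[2.2.2]octa-2,5-diene (5.5 mol %), KOH (10 mol %), toluene/H2O 10:1, 40 °C
Reagents that add atoms: none
Why: Hayashi–Miyaura asymmetric conjugate arylation, which is known for chromones, has the aryl-rhodium species bound to the C2-symmetric diene add to one face of C2=C3, and hydrolysis of the rhodium enolate then gives the (2S)-flavanone under catalyst control, the distant piperidine centre having little influence.

Step 15
Reactants: 24 (2S)-5,7-bis(benzyloxy)-2-[4-(benzyloxy)phenyl]-6-[(2S)-1-methylpiperidin-2-yl]-2,3-dihydro-4H-chromen-4-one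
Product: 25 (2S)-5,7-dihydroxy-2-(4-hydroxyphenyl)-6-[(2S)-1-methylpiperidin-2-yl]-2,3-dihydro-4H-chromen-4-one
Conditions: H2 (1 atm), Pd(OH)2/C, EtOAc/MeOH, rt; filtered and concentrated below 30 °C
Reagents that add atoms: none
Why: Catalytic hydrogenolysis removes the three O-benzyl groups under neutral conditions, which avoids the acid or base that could open ring C or ionise the C2(pip)–N bond, so both stereocentres are kept.

**Compound list**

1 | 4-aminobutan-1-ol | NCCCCO | starting material
2 | methyl chloroformate | COC(=O)Cl | starting material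
3 | methyl (4-hydroxybutyl)carbamate | COC(=O)NCCCCO | intermediate
4 | methyl {4-[(1-phenyl-1H-tetrazol-5-yl)sulfanyl]butyl}carbamate | COC(=O)NCCCCSc1nnnn1-c1ccccc1 | intermediate
5 | methyl {4-[(1-phenyl-1H-tetrazol-5-yl)sulfonyl]butyl}carbamate | COC(=O)NCCCCS(=O)(=O)c1nnnn1-c1ccccc1 | intermediate
6 | 2,4,6-trihydroxybenzaldehyde | O=Cc1c(O)cc(O)cc1O | starting material
7 | 2,6-dihydroxy-4-(methoxymethoxy)benzaldehyde | O=Cc1c(O)cc(OCOC)cc1O | intermediate
8 | 4-(methoxymethoxy)-2,6-bis(prop-2-en-1-yloxy)benzaldehyde | O=Cc1c(OCC=C)cc(OCOC)cc1OCC=C | intermediate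
9 | dipotassium salt of 5 (N- and alpha-sulfonyl C-deprotonated) | COC(=O)[N-]CCC[CH-]S(=O)(=O)c1nnnn1-c1ccccc1.[K+].[K+] | intermediate
10 | methyl {(4E)-5-[4-(methoxymethoxy)-2,6-bis(prop-2-en-1-yloxy)phenyl]pent-4-en-1-yl}carbamate | COC(=O)NCCC/C=C/c1c(OCC=C)cc(OCOC)cc1OCC=C | intermediate
11 | methyl {(4E)-5-[2,6-dihydroxy-4-(methoxymethoxy)phenyl]pent-4-en-1-yl}carbamate | COC(=O)NCCC/C=C/c1c(O)cc(OCOC)cc1O | intermediate
12 | methyl {5-[2-hydroxy-4-(methoxymethoxy)-6-oxocyclohexa-2,4-dien-1-ylidene]pentyl}carbamate | COC(=O)NCCCCC=C1C(=O)C=C(OCOC)C=C1O | intermediate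
13 | methyl (2S)-2-[2,6-dihydroxy-4-(methoxymethoxy)phenyl]piperidine-1-carboxylate | COC(=O)N1CCCC[C@H]1c1c(O)cc(OCOC)cc1O | intermediate
14 | methyl (2S)-2-[2,6-bis(benzyloxy)-4-(methoxymethoxy)phenyl]piperidine-1-carboxylate | COC(=O)N1CCCC[C@H]1c1c(OCc2ccccc2)cc(OCOC)cc1OCc1ccccc1 | intermediate
15 | (2S)-2-[2,6-bis(benzyloxy)-4-(methoxymethoxy)phenyl]-1-methylpiperidine | CN1CCCC[C@H]1c1c(OCc2ccccc2)cc(OCOC)cc1OCc1ccccc1 | intermediate
16 | N-methoxy-N-methylacetamide | CC(=O)N(C)OC | starting material
17 | {2,4-bis(benzyloxy)-6-(methoxymethoxy)-3-[(2S)-1-methylpiperidin-2-yl]phenyl}lithium | CN1CCCC[C@H]1c1c(OCc2ccccc2)cc(OCOC)c([Li])c1OCc1ccccc1 | intermediate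
18 | 1-{2,4-bis(benzyloxy)-6-(methoxymethoxy)-3-[(2S)-1-methylpiperidin-2-yl]phenyl}ethan-1-one | CN1CCCC[C@H]1c1c(OCc2ccccc2)cc(OCOC)c(C(C)=O)c1OCc1ccccc1 | intermediate
19 | N,N-dimethylformamide dimethyl acetal | COC(OC)N(C)C | starting material
20 | (2E)-1-{2,4-bis(benzyloxy)-6-(methoxymethoxy)-3-[(2S)-1-methylpiperidin-2-yl]phenyl}-3-(dimethylamino)prop-2-en-1-one | CN1CCCC[C@H]1c1c(OCc2ccccc2)cc(OCOC)c(C(=O)/C=C/N(C)C)c1OCc1ccccc1 | intermediate
21 | (2E)-1-{2,4-bis(benzyloxy)-6-hydroxy-3-[(2S)-1-methylpiperidin-2-yl]phenyl}-3-(dimethylamino)prop-2-en-1-one | CN1CCCC[C@H]1c1c(OCc2ccccc2)cc(O)c(C(=O)/C=C/N(C)C)c1OCc1ccccc1 | intermediate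
22 | 5,7-bis(benzyloxy)-6-[(2S)-1-methylpiperidin-2-yl]-4H-chromen-4-one | CN1CCCC[C@H]1c1c(OCc2ccccc2)cc2occc(=O)c2c1OCc1ccccc1 | intermediate
23 | [4-(benzyloxy)phenyl]boronic acid | OB(O)c1ccc(OCc2ccccc2)cc1 | starting material
24 | (2S)-5,7-bis(benzyloxy)-2-[4-(benzyloxy)phenyl]-6-[(2S)-1-methylpiperidin-2-yl]-2,3-dihydro-4H-chromen-4-one | CN1CCCC[C@H]1c1c(OCc2ccccc2)cc2c(c1OCc1ccccc1)C(=O)C[C@@H](c1ccc(OCc3ccccc3)cc1)O2 | intermediate
25 | (2S)-5,7-dihydroxy-2-(4-hydroxyphenyl)-6-[(2S)-1-methylpiperidin-2-yl]-2,3-dihydro-4H-chromen-4-one | CN1CCCC[C@H]1c1c(O)cc2c(c1O)C(=O)C[C@@H](c1ccc(O)cc1)O2 | target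

**Step count**

Total step count: 15.
Longest linear sequence: 13 steps (from 1 through steps 1–3 and 6–15; the ring A branch from 6 runs 12 steps).

**Steps most likely to fail**

1. Step 8 (the step that goes beyond known chemistry).
   - The facial selectivity may be eroded in three ways. Uncatalysed cyclisation of this very electron-rich styrene may compete. The benzylic C–N bond may re-ionise under the acid. The two equivalent ortho hydroxyls also offer the phosphate two ways of binding. Dimerisation of the quinone methide with unreacted styrene may lower the mass balance.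
   - The fallback uses known auxiliary chemistry, sets out from 7 and returns at 15.
   - Both phenols of 7 are benzylated (BnBr, K2CO3, DMF) to 2,6-bis(benzyloxy)-4-(methoxymethoxy)benzaldehyde F1. This is condensed with (R)-2-methylpropane-2-sulfinamide (Ti(OEt)4, THF) to the (R,E)-N-sulfinyl imine F2.
   - 4-Chlorobutylmagnesium bromide F3, made from 1-bromo-4-chlorobutane and Mg, is added in CH2Cl2 at −48 °C. The cyclic magnesium-bridged transition state should give the (R)-sulfinyl (1S)-chloropentyl sulfinamide F4, and any minor diastereomer can be removed by chromatography.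
   - KN(SiMe3)2 in THF closes the ring by 6-exo-tet displacement of chloride to the N-sulfinylpiperidine F5.
   - Brief treatment with a small excess of HCl in MeOH at 0 °C removes the sulfinyl group ahead of the aryl MOM ether and gives the secondary amine F6. Reductive methylation (aq. CH2O, NaBH(OAc)3) then delivers 15.

2. Step 14.
   - The tertiary amine may bind rhodium and stall turnover, and the electron-rich boronic acid may protodeboronate. The flavanone may also open reversibly to the chalcone in the basic aqueous medium, which would erode the configuration at C2.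
   - The fallback sets out from 18 and returns at 24. It replaces catalyst-controlled C–C bond formation by C–O ring closure and separation of diastereomers.
   - The MOM ether of 18 is cleaved (HCl, MeOH, 40 °C) to the 6-hydroxyacetophenone F7. Claisen–Schmidt condensation with 4-(benzyloxy)benzaldehyde (KOH, EtOH, rt) gives the 2'-hydroxychalcone F8.
   - Oxa-Michael closure (NaOAc, EtOH, reflux) gives 24 together with its (2R)-epimer F9. Because the piperidine centre is already fixed, the two are diastereomers and can be separated by chromatography or crystallisation. F9 is recycled by base equilibration through F8.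

3. Step 11.
   - Deprotonation of the benzylic OCH2 groups followed by Wittig rearrangement may compete with ring lithiation. Enolisation of the amide by the hindered aryllithium may return unchanged 15.
   - The fallback sets out from 15 and returns at 18. It fixes the position by electrophilic substitution instead of deprotonation and uses a more electrophilic carbonyl partner.
   - The amine is protonated with one equivalent of CF3CO2H and ring A is brominated with NBS (CH2Cl2, −20 °C) to the aryl bromide F10.
   - Bromine–lithium exchange (n-BuLi, THF, −78 °C), which is much faster than any deprotonation, gives aryllithium 17. This is trapped with acetaldehyde to the benzylic alcohol F11 (both carbinol epimers), and MnO2 oxidation gives 18.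

**Further compounds**

F1 | step 8 | 2,6-bis(benzyloxy)-4-(methoxymethoxy)benzaldehyde | O=Cc1c(OCc2ccccc2)cc(OCOC)cc1OCc1ccccc1
F2 | step 8 | (R,E)-N-{[2,6-bis(benzyloxy)-4-(methoxymethoxy)phenyl]methylidene}-2-methylpropane-2-sulfinamide | CC(C)(C)[S@@](=O)/N=C/c1c(OCc2ccccc2)cc(OCOC)cc1OCc1ccccc1
F3 | step 8 | 4-chlorobutylmagnesium bromide | ClCCCC[Mg]Br
F4 | step 8 | (R)-N-{(1S)-1-[2,6-bis(benzyloxy)-4-(methoxymethoxy)phenyl]-5-chloropentyl}-2-methylpropane-2-sulfinamide | CC(C)(C)[S@@](=O)N[C@@H](CCCCCl)c1c(OCc2ccccc2)cc(OCOC)cc1OCc1ccccc1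
F5 | step 8 | (2S)-2-[2,6-bis(benzyloxy)-4-(methoxymethoxy)phenyl]-1-[(R)-2-methylpropane-2-sulfinyl]piperidine | CC(C)(C)[S@@](=O)N1CCCC[C@H]1c1c(OCc2ccccc2)cc(OCOC)cc1OCc1ccccc1
F6 | step 8 | (2S)-2-[2,6-bis(benzyloxy)-4-(methoxymethoxy)phenyl]piperidine | N1CCCC[C@H]1c1c(OCc2ccccc2)cc(OCOC)cc1OCc1ccccc1
F7 | step 14 | 1-{2,4-bis(benzyloxy)-6-hydroxy-3-[(2S)-1-methylpiperidin-2-yl]phenyl}ethan-1-one | CN1CCCC[C@H]1c1c(OCc2ccccc2)cc(O)c(C(C)=O)c1OCc1ccccc1
F8 | step 14 | (2E)-1-{2,4-bis(benzyloxy)-6-hydroxy-3-[(2S)-1-methylpiperidin-2-yl]phenyl}-3-[4-(benzyloxy)phenyl]prop-2-en-1-one | CN1CCCC[C@H]1c1c(OCc2ccccc2)cc(O)c(C(=O)/C=C/c2ccc(OCc3ccccc3)cc2)c1OCc1ccccc1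
F9 | step 14 | (2R)-5,7-bis(benzyloxy)-2-[4-(benzyloxy)phenyl]-6-[(2S)-1-methylpiperidin-2-yl]-2,3-dihydro-4H-chromen-4-one | CN1CCCC[C@H]1c1c(OCc2ccccc2)cc2c(c1OCc1ccccc1)C(=O)C[C@H](c1ccc(OCc3ccccc3)cc1)O2
F10 | step 11 | (2S)-2-[2,6-bis(benzyloxy)-3-bromo-4-(methoxymethoxy)phenyl]-1-methylpiperidine | CN1CCCC[C@H]1c1c(OCc2ccccc2)cc(OCOC)c(Br)c1OCc1ccccc1
F11 | step 11 | 1-{2,4-bis(benzyloxy)-6-(methoxymethoxy)-3-[(2S)-1-methylpiperidin-2-yl]phenyl}ethan-1-ol (both carbinol epimers) | CN1CCCC[C@H]1c1c(OCc2ccccc2)cc(OCOC)c(C(C)O)c1OCc1ccccc1
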